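Readings and results are simulated on assumed constants, and the scatter is random.

At early times D in percent seems to take little notice of the concentration: red, at 48 mM, reads 16.7% at 4.00 min, and amber, at 24 mM, carries on from there with 20.1% at 6.00 min. So by hand, changing the concentration moves little. Waiting looks no better: amber falls from 27.0% to 25.2%, against a scatter of 0.3 percentage points, then reads 25.0%. A falling D is going somewhere, and among the suspects X is the place; the level tail suggests that D and X stand in balance.

common to all: temperature 25 °C

| charge | E | Q | remark | time |
|---|---|---|---|---|
| amber | 24 mM | 0.70 equiv | the very flask that is asked about, followed so far |  |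
| red | 48 mM | 0.70 equiv | run made earlier |  |
| flask | 24 mM | 0.700 equiv |  | 1.5 h |

| run | time / min | D / % |
|---|---|---|
| amber | 6.00 | 20.1 |
| amber | 10.0 | 24.5 |
| amber | 15.0 | 26.1 |
| amber | 25.0 | 27.0 |
| amber | 40.0 | 25.2 |
| amber | 80.0 | 25.0 |
| red | 0.250 | 1.5 |
| red | 0.833 | 5.0 |
| red | 1.33 | 6.7 |
| red | 2.00 | 10.1 |
| red | 3.00 | 13.7 |
| red | 4.00 | 16.7 |

(standard deviation of a reading: 0.3 percentage points)

- percent here means E units held: one L counts as two
- D taken out counts as made
- what was read earlier has a scatter of 0.3 percentage points, one standard deviation
- on the list of suspects stand: D <-> X; 2 E -> L; E + Q -> D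
- additions bring no volume worth counting
- the earlier runs do not show what temperature does; that part of a forecast is a guess

- gamma: at 1.5 h add Q, 100% of the amount charged, then wait 3.0 h
- alpha: at 1.5 h raise the temperature by 20 K, then wait 3.0 h
- eta: at 1.5 h take out 90% of the D then present, then wait 3.0 h
- epsilon: change nothing and wait 3.0 h more

1. D, in percent of the E first charged, at 1.5 h
2. what to do for the largest gain in D; "none" if nothing gains more than 2 percentage points (gamma / alpha / eta / epsilon / none)
3. D present, with what was taken out counted in, in percent of the E first charged, after gamma
4. D present, with what was taken out counted in, in percent of the E first charged, after epsilon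

I solve both ends and join them. At the first red pace, D alone would match the Q charge in 11.7 min, well before the tail, and amber holds less Q than E, so I take Q as the limiting reagent, stopping the turnover at 0.70 equiv of E. The tail averages 25.1%, which over that charge makes 35.9%. I carry this as the D share, the part of the turned-over E that stands as D once D and X balance.

Now the settings. Fresh Q at 0.700 equiv exceeds the 30.0% of E I reckon left, so I expect E to turn over and D to reach 35.9%, a gain of 11 points. Taking out D lets X refill it at the same share, which gains 14 points, more than fresh Q. Heat I can only guess. I commit to 25.1% now, eta unless heat beats it, 35.9% after gamma and 25.1% after epsilon.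

The forecast gives 25.1%, gamma, 42% after gamma and 25% after epsilon, reading the stall differently from me: “active Q dies, first order”.

The flask gives 25.0% at 90.0 min, with E 29.6%, Q 0% and X 45.0%. The best is alpha, gaining 32 points, ahead of eta at 14 points, gamma at 11 points and epsilon at 0 points. Gamma ends at 35.6%, beside my D share of 35.9%, and epsilon at 25.0%.

    D ⇌ X (K = 1.80, k = 0.180 min⁻¹, Ea = 75.0 kJ mol⁻¹, ΔH = −83.0 kJ mol⁻¹)
    2 E → L (k = 0.00610 L mol⁻¹ min⁻¹, Ea = 55.0 kJ mol⁻¹)
    E + Q → D, rate k3*[E]^0.5*[Q]^0.5 (k = 0.0780 min⁻¹, Ea = 81.0 kJ mol⁻¹)
    (constants at 25 °C)

The D share passes to a neighbour of this flask charged with 1.80 equiv of Q, where at 90.0 min E stands at 0% and Q at 45% of its own charge. E is the limiting reagent in that neighbour, with 0% left, so the turnover is nearly all of the E charge, and 35.9% of it should stand as D. The neighbour's X holds 64.2%, and its D is 35.7%.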